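The neighbour of dusk charged with less initiator comes at the end of this note, and it has to yield to the same two times as the three flasks here.

| flask | free monomer | initiator | temperature | time | remark |
|---|---|---|---|---|---|
| autumn | 0.18 M (in portions, 2) | 0.36 mM | 5 °C | 2.5 h | the portions of free monomer follow each other after 3.0 min, the first at the start |
| midnight | 0.18 M (in portions, 2) | 0.36 mM | 20 °C | 2.5 h | the portions of free monomer follow each other after 3.0 min, the first at the start |
| dusk | 0.18 M (in portions, 2) | 0.36 mM | −10 °C | 2.5 h | the portions of free monomer follow each other after 3.0 min, the first at the start |

    free monomer + initiator → living end + monomer in chains (k1 = 12 M⁻¹ min⁻¹, Ea1 = 60.0 kJ mol⁻¹)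
    free monomer + living end → monomer in chains + living end, rate k2*[living end]*[free monomer] (k2 = 140 M⁻¹ min⁻¹, Ea2 = 41.0 kJ mol⁻¹)
    2 free monomer → homo dimer (k3 = 3.7 × 10⁻⁴ M⁻¹ min⁻¹, Ea3 = 60.0 kJ mol⁻¹)
    monomer in chains → over-reaction product (k4 = 0.046 min⁻¹, Ea4 = 74.0 kJ mol⁻¹)
    (constants at 5 °C)

- in percentages every species weighs as the free monomer in it: one homo dimer counts as two
- where a step has two of a species, its rate is k times that concentration squared, and two are used at each turn
- constants are those at 5 °C; use the activation energies for any other temperature

1. the flask with the highest amount of monomer in chains, in percent of the free monomer charged ("all alike" if they lie within 1.5 percentage points) (autumn / midnight / dusk / all alike)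
2. final monomer in chains, as a percentage of the free monomer charged, in autumn
3. final monomer in chains, as a percentage of the free monomer charged, in midnight
4. final monomer in chains, as a percentage of the free monomer charged, in dusk

Two times carry the reckoning, taken first for dusk. The feed time is one over k2 at that temperature times the living end, set equal to the initiator charge, which makes chain growth pseudo-first-order: 54.5 min. The loss time is one over k4 at that temperature: 135 min. The loss time over the feed time is the hand-over ratio, 2.47. Above one, the feed time is the shorter of the two and the loss step is rate-limiting for the passage to over-reaction product; below one, the feed step is, and chains trail behind free monomer.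

Other times stand aside in dusk. The initiator lasts about 4.06 min, shorter than the feed time, and the homo dimer half-life at the full charge, 32900 min, is far longer.

Ea4 exceeds Ea2, so the ratio falls with heat: 1.10 in autumn and 0.528 in midnight, where control has crossed over. For two stages in series, the fraction in chains is the difference of the two decay factors, weighted by the loss time over the gap between the times. At 150 min that gives 44.4% in dusk and 0.558% in autumn, more in dusk than in autumn. In midnight the feed time is 8.01 min, so hardly any free monomer remains to feed chains.

The forecast names dusk, with 0.6%, <0.001% and 45.1% for autumn, midnight and dusk, holding that "Initiation is fast compared with the run". The simulation gives dusk, with 0.603%, 0% and 45.1%.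

The temperature dependence of the loss step is the largest single effect behind the order: without it, midnight minus dusk stands at −9.9 percentage points instead of −45 points. The neighbour of dusk with 9.0 × 10⁻⁵ M of initiator has a feed time of 218 min, so its ratio stands at 0.619 against 2.47 in dusk, below one, and the reckoning gives 28.2% in chains. That neighbour computes to 28.0% in chains, with 50.9% still free monomer.

(The numbers come from no measurement; no experiment stands behind them.)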